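**Plan**

- Retrosynthesis: the three phenols are masked as benzyl ethers, the C4 carbinol is traced back to a ketone, and a methoxycarbonyl group is put back on C3. The resulting oxan-4-one is then cut at C5–C6, C2–C3 and O1–C2.
- Enabling feature: the oxane is numbered O1, C2 (bearing ring A, the 3-methoxy-4,5-dihydroxyphenyl group), C3, C4 (carbinol), C5, C6 (bearing the C7–C8 link to ring B, the 4-hydroxyphenyl group). C3–C4–C5 is the backbone of an acetoacetate dianion, and C2 and C6 are the carbonyl carbons of two aldehydes.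
- Forward: the bis-silyl dienolate of methyl acetoacetate is joined through its terminal carbon to 3-(4-benzyloxyphenyl)propanal (chain C3–C8). In the same flask 3,4-bis(benzyloxy)-5-methoxybenzaldehyde is condensed at C3 and the hydroxyl closes the only new ring. Decarboxylation, ketone reduction and debenzylation follow.
- Stereochemistry: C6 comes from the Ti(OiPr)4/(R)-BINOL vinylogous aldol. C2 (and the transient C3) come from reversible oxa-Michael closure to the all-equatorial chair. C4 comes from axial hydride delivery to the 2,6-cis ketone.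

Key step: step 6

Assumption: (R)-BINOL is taken to give the 5S aldol adduct, by analogy with the facial sense of this titanium catalyst with aromatic aldehydes, which corresponds to the S descriptor for an aliphatic aldehyde. Should the sense be the opposite, (S)-BINOL is used and nothing else changes.

**Route**

Step 1
Reactants: 1 3,4-dihydroxy-5-methoxybenzaldehyde
Product: 2 3,4-bis(benzyloxy)-5-methoxybenzaldehyde
Conditions: BnBr (2.5 equiv), K2CO3 (3 equiv), DMF, 60 °C
Reagents that add atoms: benzyl bromide, BrCc1ccccc1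
Why: Williamson ether synthesis, in which carbonate deprotonates both phenols and the phenoxides displace bromide from benzyl bromide while the aldehyde is inert.

Step 2
Reactants: 3 3-(4-hydroxyphenyl)propan-1-ol
Product: 4 3-(4-benzyloxyphenyl)propan-1-ol
Conditions: BnBr (1.1 equiv), K2CO3, acetone, reflux
Reagents that add atoms: benzyl bromide, BrCc1ccccc1
Why: Williamson etherification that should be chemoselective, because K2CO3 deprotonates the phenol but not the aliphatic alcohol.

Step 3
Reactants: 4 3-(4-benzyloxyphenyl)propan-1-ol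
Product: 5 3-(4-benzyloxyphenyl)propanal
Conditions: TEMPO (10 mol %), PhI(OAc)2 (1.1 equiv), CH2Cl2, rt
Reagents that add atoms: none
Why: TEMPO-catalysed (oxoammonium) oxidation of a primary alcohol, which stops at the aldehyde under anhydrous conditions and leaves the benzyl ether untouched.

Step 4
Reactants: 6 methyl acetoacetate
Product: 7 methyl 3-(trimethylsilyloxy)but-2-enoate
Conditions: Me3SiCl, Et3N, hexane, rt
Reagents that add atoms: chlorotrimethylsilane, C[Si](C)(C)Cl
Why: Silyl enol ether formation by amine-mediated enolisation of the β-ketoester and O-silylation at the ketone oxygen; the alkene geometry is of no consequence.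

Step 5
Reactants: 7 methyl 3-(trimethylsilyloxy)but-2-enoate
Product: 8 1-methoxy-1,3-bis(trimethylsilyloxy)buta-1,3-diene
Conditions: LiN(iPr)2, THF, −78 °C; then Me3SiCl, −78 °C to 0 °C
Reagents that add atoms: chlorotrimethylsilane, C[Si](C)(C)Cl
Why: Kinetic deprotonation of the γ-methyl group gives the extended ester enolate, which is trapped on oxygen by the chlorosilane (silyl ketene acetal formation).

Step 6
Reactants: 8 1-methoxy-1,3-bis(trimethylsilyloxy)buta-1,3-diene; 5 3-(4-benzyloxyphenyl)propanal; 2 3,4-bis(benzyloxy)-5-methoxybenzaldehyde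
Product: 11 methyl (2S,3R,6S)-2-[3,4-bis(benzyloxy)-5-methoxyphenyl]-6-[2-(4-benzyloxyphenyl)ethyl]-4-oxooxane-3-carboxylate, via hydroxy ketoester 9 (not isolated), via arylidene ketoester 10 (not isolated)
Conditions: 5, 8 (1.1 equiv), Ti(OiPr)4 (8 mol %), (R)-BINOL (8 mol %), 4 Å MS, THF, −78 °C to rt; then 2, TiCl4, −78 °C to −20 °C; H2O
Reagents that add atoms: none
Why: The titanium BINOLate binds aldehyde 5 and the terminal (γ) carbon of silyl dienolate 8 adds to one carbonyl face in a vinylogous Mukaiyama aldol, forming C5–C6 and giving 9, whose S carbinol (the later C6) is set by the ligand. TiCl4 then turns the β-ketoester unit of 9 into a titanium enolate that condenses with aldehyde 2 (Knoevenagel, bond C2–C3) to arylidene 10, and the δ-oxygen adds to the arylidene carbon in a 6-endo-trig oxa-Michael closure (bond O1–C2) that forms the oxane ring. The closest known reaction type is the one-pot Maitland–Japp synthesis of 2,6-cis-tetrahydropyran-4-ones from a bis-silyl dienolate and two aldehydes, with a titanium–BINOL aldol as the asymmetric stage. C2 and C3 are set relative to C6 under thermodynamic control: the electron-rich ring A makes the oxa-Michael addition reversible and C3 is epimerisable, so the product should settle in the chair with ring A, the ester and the arylethyl chain all equatorial. The step needs γ- over α-regioselectivity, secured by the higher nucleophilicity of the terminal carbon of the bis-silyl dienolate, and chemoselectivity between the two aldehydes, secured by letting 5 and 8 be consumed before 2 and TiCl4 are added.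

Step 7
Reactants: 11 methyl (2S,3R,6S)-2-[3,4-bis(benzyloxy)-5-methoxyphenyl]-6-[2-(4-benzyloxyphenyl)ethyl]-4-oxooxane-3-carboxylate
Product: 12 (2S,6S)-2-[3,4-bis(benzyloxy)-5-methoxyphenyl]-6-[2-(4-benzyloxyphenyl)ethyl]oxan-4-one
Conditions: DMF/H2O (20:1), 160 °C (microwave)
Reagents that add atoms: none
Why: Krapcho-type dealkoxycarbonylation, in which the β-ketoester is hydrolysed in hot wet DMF and the β-keto acid loses CO2 through a cyclic transition state; the 2,6-cis arrangement is the thermodynamic one and should persist even if the ring opens and recloses.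

Step 8
Reactants: 12 (2S,6S)-2-[3,4-bis(benzyloxy)-5-methoxyphenyl]-6-[2-(4-benzyloxyphenyl)ethyl]oxan-4-one
Product: 13 (2S,4R,6S)-2-[3,4-bis(benzyloxy)-5-methoxyphenyl]-6-[2-(4-benzyloxyphenyl)ethyl]oxan-4-ol
Conditions: NaBH4, MeOH/THF, −20 °C
Reagents that add atoms: none
Why: Borohydride reduction of a chair ketone with both flanking substituents equatorial, where the small hydride attacks along the axial trajectory and should give the equatorial 4R alcohol, cis to both substituents.

Step 9
Reactants: 13 (2S,4R,6S)-2-[3,4-bis(benzyloxy)-5-methoxyphenyl]-6-[2-(4-benzyloxyphenyl)ethyl]oxan-4-ol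
Product: 14 (2S,4R,6S)-2-(3,4-dihydroxy-5-methoxyphenyl)-6-[2-(4-hydroxyphenyl)ethyl]oxan-4-ol
Conditions: H2 (1 atm), 10% Pd/C, EtOAc/MeOH, rt
Reagents that add atoms: none
Why: Catalytic hydrogenolysis of the three aryl benzyl ethers; the ring C2–O1 bond, a hindered secondary benzylic dialkyl ether, should cleave far more slowly, and the reaction is stopped after three equivalents of hydrogen with no stereocentre touched.

**Compound list**

1 | 3,4-dihydroxy-5-methoxybenzaldehyde | COc1cc(C=O)cc(O)c1O | starting material
2 | 3,4-bis(benzyloxy)-5-methoxybenzaldehyde | COc1cc(C=O)cc(OCc2ccccc2)c1OCc1ccccc1 | intermediate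
3 | 3-(4-hydroxyphenyl)propan-1-ol | OCCCc1ccc(O)cc1 | starting material
4 | 3-(4-benzyloxyphenyl)propan-1-ol | OCCCc1ccc(OCc2ccccc2)cc1 | intermediate
5 | 3-(4-benzyloxyphenyl)propanal | O=CCCc1ccc(OCc2ccccc2)cc1 | intermediate
6 | methyl acetoacetate | COC(=O)CC(C)=O | starting material
7 | methyl 3-(trimethylsilyloxy)but-2-enoate (E/Z mixture) | COC(=O)C=C(C)O[Si](C)(C)C | intermediate
8 | 1-methoxy-1,3-bis(trimethylsilyloxy)buta-1,3-diene (ketene acetal geometry undefined) | COC(O[Si](C)(C)C)=CC(=C)O[Si](C)(C)C | intermediate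
9 | methyl (5S)-7-(4-benzyloxyphenyl)-5-hydroxy-3-oxoheptanoate (formed in the flask) | COC(=O)CC(=O)C[C@@H](O)CCc1ccc(OCc2ccccc2)cc1 | intermediate
10 | methyl (5S)-2-[3,4-bis(benzyloxy)-5-methoxybenzylidene]-7-(4-benzyloxyphenyl)-5-hydroxy-3-oxoheptanoate (formed in the flask, alkene geometry undefined) | COC(=O)C(=Cc1cc(OC)c(OCc2ccccc2)c(OCc2ccccc2)c1)C(=O)C[C@@H](O)CCc1ccc(OCc2ccccc2)cc1 | intermediate
11 | methyl (2S,3R,6S)-2-[3,4-bis(benzyloxy)-5-methoxyphenyl]-6-[2-(4-benzyloxyphenyl)ethyl]-4-oxooxane-3-carboxylate (2,6-cis, ester trans to ring A) | COc1cc([C@@H]2[C@@H](C(=O)OC)C(=O)C[C@H](CCc3ccc(OCc4ccccc4)cc3)O2)cc(OCc2ccccc2)c1OCc1ccccc1 | intermediate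
12 | (2S,6S)-2-[3,4-bis(benzyloxy)-5-methoxyphenyl]-6-[2-(4-benzyloxyphenyl)ethyl]oxan-4-one (2,6-cis) | COc1cc([C@@H]2CC(=O)C[C@H](CCc3ccc(OCc4ccccc4)cc3)O2)cc(OCc2ccccc2)c1OCc1ccccc1 | intermediate
13 | (2S,4R,6S)-2-[3,4-bis(benzyloxy)-5-methoxyphenyl]-6-[2-(4-benzyloxyphenyl)ethyl]oxan-4-ol (all-cis) | COc1cc([C@@H]2C[C@H](O)C[C@H](CCc3ccc(OCc4ccccc4)cc3)O2)cc(OCc2ccccc2)c1OCc1ccccc1 | intermediate
14 | (2S,4R,6S)-2-(3,4-dihydroxy-5-methoxyphenyl)-6-[2-(4-hydroxyphenyl)ethyl]oxan-4-ol (all-cis) | COc1cc([C@@H]2C[C@H](O)C[C@H](CCc3ccc(O)cc3)O2)cc(O)c1O | target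

**Step count**

Total steps: 9. Longest linear sequence: 6 steps (3 → 4 → 5 → 11 → 12 → 13 → 14; the branch 6 → 7 → 8 → 11 → 14 is equally long).

**Steps most likely to fail**

Step 6. Facial selectivity of the titanium–BINOL aldol may be modest for an unbranched aliphatic aldehyde. The Knoevenagel stage may stall because the trioxygenated aldehyde is a poor electrophile. TiCl4 may also strip a benzyl group from the vicinally oxygenated ring. The fallback sets out from 5 and comes back at 11, and builds the stereocentre by asymmetric hydrogenation instead of by aldol addition. Aldehyde 5 is homologated with methyl diazoacetate and catalytic SnCl2 (Roskamp reaction) to methyl 5-(4-benzyloxyphenyl)-3-oxopentanoate F1. Noyori hydrogenation with RuCl2[(S)-BINAP] in methanol should give methyl (3S)-5-(4-benzyloxyphenyl)-3-hydroxypentanoate F2, the sense following that of simple 3-oxoalkanoates. Claisen condensation of F2 with excess lithium enolate of methyl acetate (LiN(iPr)2, THF, −78 to −30 °C) gives hydroxy ketoester 9, now isolated. Compounds 9 and 2 are then cyclised in a separate operation with Yb(OTf)3 in CH2Cl2 at rt, through 10, to give 11 under the same thermodynamic control.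

Step 7. At 160 °C the ring may open by retro-oxa-Michael reaction and the open enone may dehydrate or oligomerise before it recloses, and hydrolysis of the hindered ester may be slow. The fallback sets out from 5 and 2 and comes back at 12, replacing the methyl ester by an allyl ester so that the carboxyl group leaves at room temperature.
- Commercial allyl acetoacetate is silylated as in steps 4 and 5, first to allyl 3-(trimethylsilyloxy)but-2-enoate F3 and then to 1-(allyloxy)-1,3-bis(trimethylsilyloxy)buta-1,3-diene F4.
- The step 6 protocol with 5 and 2 leads through allyl (5S)-7-(4-benzyloxyphenyl)-5-hydroxy-3-oxoheptanoate F5 and allyl (5S)-2-[3,4-bis(benzyloxy)-5-methoxybenzylidene]-7-(4-benzyloxyphenyl)-5-hydroxy-3-oxoheptanoate F6, neither isolated.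
- The cascade ends at allyl (2S,3R,6S)-2-[3,4-bis(benzyloxy)-5-methoxyphenyl]-6-[2-(4-benzyloxyphenyl)ethyl]-4-oxooxane-3-carboxylate F7.
- Catalytic Pd(PPh3)4 and morpholine in THF at rt transfer the allyl group to the amine (Tsuji-type deallylation). The liberated (2S,3R,6S)-2-[3,4-bis(benzyloxy)-5-methoxyphenyl]-6-[2-(4-benzyloxyphenyl)ethyl]-4-oxooxane-3-carboxylic acid F8 loses CO2 at that temperature and gives 12.

Step 9. Hydrogenolytic opening of the ring at the benzylic C2–O1 bond, which is activated by the para-oxygen of ring A, may compete with removal of the last benzyl ether, and the catechol formed is prone to air oxidation during a prolonged reaction. The fallback sets out from 13 and comes back at 14, removing the benzyl groups by Lewis-acid dealkylation instead of by hydrogen. BCl3 with pentamethylbenzene as benzyl-cation scavenger in CH2Cl2 at −78 °C, followed by a methanol quench, should cleave the three aryl benzyl ethers while the aryl methyl ether and the oxane survive at this temperature. The borate formed at the C4 hydroxyl hydrolyses on work-up, and no new compound arises on the way (F0).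

Further compounds
F1 | step 6 | methyl 5-(4-benzyloxyphenyl)-3-oxopentanoate | COC(=O)CC(=O)CCc1ccc(OCc2ccccc2)cc1
F2 | step 6 | methyl (3S)-5-(4-benzyloxyphenyl)-3-hydroxypentanoate | COC(=O)C[C@@H](O)CCc1ccc(OCc2ccccc2)cc1
F3 | step 7 | allyl 3-(trimethylsilyloxy)but-2-enoate | C=CCOC(=O)C=C(C)O[Si](C)(C)C
F4 | step 7 | 1-(allyloxy)-1,3-bis(trimethylsilyloxy)buta-1,3-diene | C=CCOC(O[Si](C)(C)C)=CC(=C)O[Si](C)(C)C
F5 | step 7 | allyl (5S)-7-(4-benzyloxyphenyl)-5-hydroxy-3-oxoheptanoate | C=CCOC(=O)CC(=O)C[C@@H](O)CCc1ccc(OCc2ccccc2)cc1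
F6 | step 7 | allyl (5S)-2-[3,4-bis(benzyloxy)-5-methoxybenzylidene]-7-(4-benzyloxyphenyl)-5-hydroxy-3-oxoheptanoate | C=CCOC(=O)C(=Cc1cc(OC)c(OCc2ccccc2)c(OCc2ccccc2)c1)C(=O)C[C@@H](O)CCc1ccc(OCc2ccccc2)cc1
F7 | step 7 | allyl (2S,3R,6S)-2-[3,4-bis(benzyloxy)-5-methoxyphenyl]-6-[2-(4-benzyloxyphenyl)ethyl]-4-oxooxane-3-carboxylate | COc1cc([C@@H]2[C@@H](C(=O)OCC=C)C(=O)C[C@H](CCc3ccc(OCc4ccccc4)cc3)O2)cc(OCc2ccccc2)c1OCc1ccccc1
F8 | step 7 | (2S,3R,6S)-2-[3,4-bis(benzyloxy)-5-methoxyphenyl]-6-[2-(4-benzyloxyphenyl)ethyl]-4-oxooxane-3-carboxylic acid | COc1cc([C@@H]2[C@@H](C(=O)O)C(=O)C[C@H](CCc3ccc(OCc4ccccc4)cc3)O2)cc(OCc2ccccc2)c1OCc1ccccc1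
F0 | step 9 | none | none
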